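## Analysis of the target

The target (21) is an isoflavone: a 4H-chromen-4-one whose benzo ring A (C4a, C5, C6, C7, C8, C8a) is fused to the pyranone ring C (O1, C2, C3, C4), with a 2,4,5-trimethoxyphenyl ring B on C3. Ring A atoms of all intermediates are referred to below by this numbering. The molecule has no stereocenter and no configured double bond, so the problem is purely one of regiochemistry. Ring A carries no hydrogen: C4a (bonded to the C4 carbonyl), C5–OH, C6–CH2CH=CMe2, C7–OMe, C8–OH and C8a–O1, four oxygens in four different states. The sensitive features are the prenyl group (it adds HCl, cyclises onto a neighbouring free hydroxyl under acid, and rules out hydrogenolysis), the 5,8-dihydroxy pair (a para-hydroquinone on a very electron-rich ring, easily oxidised) and C2 of the chromone, which opens with strong base. The hard points are to put prenyl on C6 and not C8, to methylate O7 alone, and to tell O5 from O8a, both of which flank C4a, when ring C is closed. The strategy rests on the run C5(OH)–C6(alkyl)–C7(O-alkyl), followed by the oxygenated carbons C8 and C8a and by C4a, which only needs a later acylation. A hydroxyl, then the alkyne's carbon substituent, then its alkoxy group is the pattern that the union of a vinylketene with an alkoxyalkyne lays down, the ketene carbonyl carbon becoming C5.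

## Retrosynthetic reasoning

**21 to 20.** The last operation should be the cleavage of the O5–CH3 and O8–CH(CH3)2 bonds of 20. The free hydroquinone and a free 5-hydroxyl beside the prenyl group are the most fragile features, so they are unmasked at the end. One boron Lewis acid addresses both bonds, one as a secondary alkyl ether and the other as a methyl ether chelated to the C4 carbonyl. The O7 and ring B methyl ethers have neither handle.

**20 to 18.** Cutting O1–C2 and C2–C3 removes C2 as a one-carbon unit at the formic acid oxidation level and leaves the 2-hydroxyaryl benzyl ketone 18. This cut is preferred because ring B, C3 and C4 then form one arylacetyl unit. The forward reaction must aminomethylenate the ketone methylene and close through O8a only, which requires O5 blocked and O8a free.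

**18 to 17.** The O8a isopropyl group is put back. In the forward sense one of the two ethers flanking the ketone has to be cleaved, and it must be the secondary alkyl ether at O8a rather than the methyl ether at O5. The chelate of the ketone with a boron halide provides this selectivity.

**17 to 14 and 15.** The C4–C4a bond is cut as a Friedel–Crafts acylation of arene 14 by acid 15. C4a is the only CH of ring A and is ortho, ortho and para to three ether oxygens, so no regiochemical question arises and the two halves join convergently.

**14 to 13.** The O5–CH3 bond is cut to phenol 13. Capping this one hydroxyl is what later distinguishes O5 from O8a.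

**13 to 4 and 8.** This is the central disconnection: the C5–C6, C7–C8 and C4a–C5 bonds are cut, opening ring A into cyclobutenone 4 and ynol ether 8, with 9, 10, 11 and 12 as the species on the way. It delivers the hydroxyl, the prenyl group, the methoxy group and both isopropoxy groups in their final positions in one step. The other way, prenylating a preformed arene between two oxygens, would need a regiocontrol device of its own. The forward reaction has to fix the orientation in which the ketene and the alkyne combine.

**4 to 3, 2 and 1.** Cyclobutenone 4 is squarate 1 with one carbonyl oxygen removed. The C–O bond is reinstated as the thiocarbonyl derivative 3 of alcohol 2, and 2 is the mono-reduction product of 1. The oxygen is removed by a radical chain and not through a cation. The cation derived from 2 carries its charge on the alkoxy-bearing carbon, so it would take up hydride there or lose an isopropyl group.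

**8 to 5 and 6.** The propargylic C–C bond of 8 is cut to the alkoxyacetylide 7, made in one flask from chloroacetal 5, and prenyl bromide 6.

## Alternatives that were turned down

**Alternative 1:** Here the C3–C4 bond is disconnected. The forward key step is a carbene-catalysed intramolecular crossed benzoin reaction of keto aldehyde A1. The acyl anion equivalent generated at the aldehyde adds to the tethered aryl ketone and closes ring C as the racemic tertiary alcohol A2, which is then dehydrated across C2–C3. In its favour, this closure is mild, free of Lewis acids and well precedented for aldehyde–ketone pairs, and ring B is in place from the start. On ring C this alternative is stronger than the chosen route, which needs a boron halide to free O8a. Against it, A2 has a hydrogen at C6. The prenyl group would have to be introduced late, between two ether oxygens on a ring deactivated by the chromone carbonyl, by halogenation and cross-coupling or a similar multi-step detour. The tetraoxygenated benzaldehyde half of A1, with three different oxygen substituents, needs a lengthy aromatic synthesis of its own, and a stereocenter is made only to be destroyed. The chosen strategy instead sets the prenyl group and all four ring A oxygens in one ring-forming step from two small building blocks.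

**Alternative 2:** Ring A is disconnected at C4a–C5 by a thermal ring expansion of the squarate-derived 4-hydroxy-4-(dihydropyranyl)cyclobutenone A3. Ring opening gives a dienylketene, six-electron electrocyclisation closes ring A, and the 5,8-hydroquinone A4 results, fused to a ketal-masked chromanone. This key step has firmer precedent than the one chosen. The order of the squarate substitutions fixes prenyl next to C5 and methoxy next to C8, and both hydroxyls arrive free, so no dealkylation beside a prenyl group is needed. On these points it is the stronger plan. Against it, A4 is an air-sensitive hydroquinone that must be reprotected, and the lithiated dihydropyranone ketal needed for A3 is an awkward reagent. Ring C also arrives saturated and without ring B, so ketal removal, dehydrogenation, C3 halogenation and an aryl cross-coupling must follow. The chosen strategy attaches ring B, C3 and C4 in one Friedel–Crafts bond and needs fewer steps after the ring A construction.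

**Alternative 3:** The C4–C4a bond is disconnected within ring C. The (Z)-3-aryloxy-2-arylacrylic acid A5 is activated as a mixed anhydride and its acylium ion attacks C4a, giving isoflavone A6. In its favour are short, convergent access from a phenol and an arylacetic acid derivative, an intramolecular acylation of an activated ring, and no unusual intermediate. Up to the isoflavone core it is at least as dependable as the chosen route. Against it, A6 again has a hydrogen at C6, so the same late prenylation problem as in alternative 1 arises. The differentiated tetraoxygenated phenol must be prepared separately, and the aryloxy and carboxyl groups must be cis for closure. The chosen strategy writes the prenyl group into ring A as the ring is formed and so avoids substituting a deactivated, crowded chromone.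

Key step: step 5

Assumption: 2,4,5-trimethoxyphenylacetic acid (15) is treated as a catalogue compound; compounds 2, 3 and 10 are racemic and their stereocenters are removed again, so no stereocontrol is needed.

## Route

**Step 1**
Reactants: 1 diisopropyl squarate [3,4-di(propan-2-yloxy)cyclobut-3-ene-1,2-dione]
Product: 2 (±)-4-hydroxy-2,3-di(propan-2-yloxy)cyclobut-2-en-1-one
Conditions: LiAlH(OtBu)3 (1.1 equiv), THF, −78 → −20 °C; aq. potassium sodium tartrate (KNaC4H4O6), no acid
Reagents that add atoms: none
Why: 1,2-Reduction of one of the two equivalent vinylogous-ester carbonyls by a mild, bulky hydride; the aluminium alkoxide formed protects the second carbonyl, and the new stereocenter (racemic) disappears in step 3.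

**Step 2**
Reactants: 2 (±)-4-hydroxy-2,3-di(propan-2-yloxy)cyclobut-2-en-1-one
Product: 3 (±)-O-[4-oxo-2,3-di(propan-2-yloxy)cyclobut-2-en-1-yl] 1H-imidazole-1-carbothioate
Conditions: 1,1'-thiocarbonyldiimidazole (1.3 equiv), DMAP (0.1 equiv), CH2Cl2, 0 °C → rt; short plug of Et3N-deactivated silica, used at once
Reagents that add atoms: 1,1'-thiocarbonyldiimidazole, S=C(n1ccnc1)n1ccnc1
Why: O-Thioacylation of the secondary alcohol, the first half of a Barton–McCombie deoxygenation; the medium is acid-free, so 2 should not collapse to the isopropyl semisquarate, and prompt use forestalls allylic O-to-S transposition.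

**Step 3**
Reactants: 3 (±)-O-[4-oxo-2,3-di(propan-2-yloxy)cyclobut-2-en-1-yl] 1H-imidazole-1-carbothioate
Product: 4 2,3-di(propan-2-yloxy)cyclobut-2-en-1-one
Conditions: Bu3SnH (1.5 equiv), Et3B (0.2 equiv), trace air, toluene, 0 °C → rt; KF/silica, chromatography on Et3N-deactivated silica
Reagents that add atoms: none
Why: Barton–McCombie radical deoxygenation; the stannyl radical adds to C=S, fragmentation gives the delocalised 4-oxocyclobutenyl radical, and Bu3SnH should transfer hydrogen to the CH terminus, which carries more spin than the alkoxy-bearing terminus, is less hindered, and keeps the dialkoxy enone. Initiation with Et3B at or below room temperature keeps 4 below the temperature of its own ring opening.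

**Step 4**
Reactants: 5 2-chloro-1,1-dimethoxyethane (chloroacetaldehyde dimethyl acetal); 6 1-bromo-3-methylbut-2-ene (prenyl bromide)
Product: 8 1-methoxy-5-methylhex-4-en-1-yne, via sodium methoxyethynide 7 (not isolated)
Conditions: NaNH2 (3.0 equiv), liq. NH3, −33 °C; then 6, Et2O, −40 °C → rt (NH3 evaporated); distillation under reduced pressure
Reagents that add atoms: none
Why: Amide removes HCl and methanol from the chloroacetal and deprotonates the resulting methoxyacetylene to 7, which is alkylated by SN2 at the primary allylic carbon; with exactly three equivalents no base is left to isomerise the skipped enyne.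

**Step 5**
Reactants: 4 2,3-di(propan-2-yloxy)cyclobut-2-en-1-one; 8 1-methoxy-5-methylhex-4-en-1-yne
Product: 13 3-methoxy-2-(3-methylbut-2-en-1-yl)-4,5-di(propan-2-yloxy)phenol, via vinylketene 9 (not isolated), via vinylcyclobutenone 10 (not isolated), via dienylketene 11 (not isolated), via cyclohexadienone 12 (not isolated)
Conditions: 8 (1.5 equiv), toluene (0.5 M), Ar, 80 °C then 110 °C; then K2CO3, MeOH, rt
Reagents that add atoms: none
Why: This is a Danheiser benzannulation of a cyclobutenone with a heteroatom-substituted alkyne, the 2,3-dialkoxycyclobutenone being a new ketene source for it. Heating opens 4 by four-electron electrocyclic ring opening to vinylketene 9; the nucleophilic, prenyl-bearing carbon of 8 attacks the ketene carbonyl carbon and the [2+2] adduct 10 closes with the methoxy-bearing carbon on the ketene alpha carbon. A second four-electron opening of 10, with isopropoxy turning outward and the alkenyl group inward, gives the (Z)-dienylketene 11, which closes ring A by six-electron electrocyclisation between the ketene carbon and the terminal CH2 (the C4a–C5 bond) to dienone 12, and tautomerisation gives phenol 13. The three new ring bonds are C5–C6, C7–C8 and C4a–C5, and no stereocenter remains because that of 10 is lost on ring opening. The selectivity required is the orientation of the ketene–alkyne union; the polarisation of the ynol ether secures it and places prenyl between the new hydroxyl and the methoxy group, whereas a direct [4+2] union would give the other regioisomer and is not the path such cascades take. A methyl ynol ether has no hydrogen for retro-ene loss of an alkene, the prenyl alkene is far less nucleophilic than the ynol ether and is not placed for intramolecular ketene capture, and the excess of 8 should keep 9 from dimerising. The carbonate treatment returns any aryl ester formed when 13 captures 9.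

**Step 6**
Reactants: 13 3-methoxy-2-(3-methylbut-2-en-1-yl)-4,5-di(propan-2-yloxy)phenol
Product: 14 1,3-dimethoxy-2-(3-methylbut-2-en-1-yl)-4,5-di(propan-2-yloxy)benzene
Conditions: MeI (2 equiv), K2CO3 (2 equiv), acetone, 50 °C
Reagents that add atoms: iodomethane, CI
Why: Williamson etherification of the only hydroxyl; O5 is capped so that, of the two oxygens flanking C4a, only O8a can later be freed and close ring C.

**Step 7**
Reactants: 14 1,3-dimethoxy-2-(3-methylbut-2-en-1-yl)-4,5-di(propan-2-yloxy)benzene; 15 2-(2,4,5-trimethoxyphenyl)acetic acid
Product: 17 1-[4,6-dimethoxy-5-(3-methylbut-2-en-1-yl)-2,3-di(propan-2-yloxy)phenyl]-2-(2,4,5-trimethoxyphenyl)ethan-1-one, via acyl trifluoroacetate 16 (not isolated)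
Conditions: (CF3CO)2O (2.5 equiv), CH2Cl2, 0 °C → rt; cold sat. aq. NaHCO3
Reagents that add atoms: none
Why: Friedel–Crafts acylation by the mixed anhydride 16; C4a is the only ring A CH and is ortho to two alkoxy groups and para to the C7 methoxy group, so it should outcompete the less activated CH positions of ring B. No metal halide or mineral acid is present, and the prenyl group has no ortho hydroxyl to cyclise onto.

**Step 8**
Reactants: 17 1-[4,6-dimethoxy-5-(3-methylbut-2-en-1-yl)-2,3-di(propan-2-yloxy)phenyl]-2-(2,4,5-trimethoxyphenyl)ethan-1-one
Product: 18 1-[2-hydroxy-4,6-dimethoxy-5-(3-methylbut-2-en-1-yl)-3-(propan-2-yloxy)phenyl]-2-(2,4,5-trimethoxyphenyl)ethan-1-one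
Conditions: BCl3 (1.2 equiv, 1 M in CH2Cl2), CH2Cl2, −78 °C; cold sat. aq. NaHCO3
Reagents that add atoms: none
Why: Chelation-controlled ether cleavage; BCl3 bridges the ketone oxygen and an ortho ether oxygen, and the secondary isopropyl group at O8a ionises far more readily than the methyl group at O5, after which the boron chelate occupies the carbonyl. The non-chelated isopropyl ether at O8 and the remaining methyl ethers should react only at higher temperature.

**Step 9**
Reactants: 18 1-[2-hydroxy-4,6-dimethoxy-5-(3-methylbut-2-en-1-yl)-3-(propan-2-yloxy)phenyl]-2-(2,4,5-trimethoxyphenyl)ethan-1-one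
Product: 20 5,7-dimethoxy-6-(3-methylbut-2-en-1-yl)-8-(propan-2-yloxy)-3-(2,4,5-trimethoxyphenyl)-4H-chromen-4-one, via enaminone 19 (not isolated)
Conditions: Me2NCH(OMe)2 (3 equiv), toluene, 90 °C; then AcOH (cat.), 60 °C
Reagents that add atoms: N,N-dimethylformamide dimethyl acetal, COC(OC)N(C)C
Why: Aminomethylenation of the activated ketone methylene gives enaminone 19; the O8a hydroxyl adds to its beta carbon (6-endo) and dimethylamine is lost, giving the chromen-4-one. O5 is methylated, so closure through the wrong oxygen is excluded, and the neutral medium spares the prenyl group.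

**Step 10**
Reactants: 20 5,7-dimethoxy-6-(3-methylbut-2-en-1-yl)-8-(propan-2-yloxy)-3-(2,4,5-trimethoxyphenyl)-4H-chromen-4-one
Product: 21 5,8-dihydroxy-7-methoxy-6-(3-methylbut-2-en-1-yl)-3-(2,4,5-trimethoxyphenyl)-4H-chromen-4-one
Conditions: BCl3 (4 equiv), CH2Cl2, −78 → −10 °C; poured into cold aq. NaHCO3, work-up under Ar
Reagents that add atoms: none
Why: BCl3 cleaves the isopropyl aryl ether at O8 and, through the six-membered chelate with the C4 carbonyl, the peri methyl ether at O5; the C7 and ring B methyl ethers have no carbonyl partner and should persist at this temperature. The O5–boron chelate keeps the new hydroxyl from adding to the prenyl group until the buffered quench.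

## Compound list

1 | diisopropyl squarate [3,4-di(propan-2-yloxy)cyclobut-3-ene-1,2-dione] | CC(C)OC1=C(OC(C)C)C(=O)C1=O | starting material
2 | (±)-4-hydroxy-2,3-di(propan-2-yloxy)cyclobut-2-en-1-one | CC(C)OC1=C(OC(C)C)C(=O)C1O | intermediate
3 | (±)-O-[4-oxo-2,3-di(propan-2-yloxy)cyclobut-2-en-1-yl] 1H-imidazole-1-carbothioate | CC(C)OC1=C(OC(C)C)C(=O)C1OC(=S)n1ccnc1 | intermediate
4 | 2,3-di(propan-2-yloxy)cyclobut-2-en-1-one | CC(C)OC1=C(OC(C)C)C(=O)C1 | intermediate
5 | 2-chloro-1,1-dimethoxyethane | COC(CCl)OC | starting material
6 | 1-bromo-3-methylbut-2-ene | CC(C)=CCBr | starting material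
7 | sodium methoxyethynide | [Na+].[C-]#COC | intermediate (not isolated)
8 | 1-methoxy-5-methylhex-4-en-1-yne | COC#CCC=C(C)C | intermediate
9 | 2,3-di(propan-2-yloxy)buta-1,3-dien-1-one | C=C(OC(C)C)C(OC(C)C)=C=O | intermediate (not isolated)
10 | (±)-3-methoxy-2-(3-methylbut-2-en-1-yl)-4-(propan-2-yloxy)-4-[1-(propan-2-yloxy)ethenyl]cyclobut-2-en-1-one | C=C(OC(C)C)C1(OC(C)C)C(OC)=C(CC=C(C)C)C1=O | intermediate (not isolated)
11 | (3Z)-3-methoxy-2-(3-methylbut-2-en-1-yl)-4,5-di(propan-2-yloxy)hexa-1,3,5-trien-1-one | O=C=C(CC=C(C)C)/C(OC)=C(/OC(C)C)C(OC(C)C)=C | intermediate (not isolated)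
12 | 3-methoxy-2-(3-methylbut-2-en-1-yl)-4,5-di(propan-2-yloxy)cyclohexa-2,4-dien-1-one | O=C1CC(OC(C)C)=C(OC(C)C)C(OC)=C1CC=C(C)C | intermediate (not isolated)
13 | 3-methoxy-2-(3-methylbut-2-en-1-yl)-4,5-di(propan-2-yloxy)phenol | CC(C)Oc1cc(O)c(CC=C(C)C)c(OC)c1OC(C)C | intermediate
14 | 1,3-dimethoxy-2-(3-methylbut-2-en-1-yl)-4,5-di(propan-2-yloxy)benzene | COc1cc(OC(C)C)c(OC(C)C)c(OC)c1CC=C(C)C | intermediate
15 | 2-(2,4,5-trimethoxyphenyl)acetic acid | COc1cc(OC)c(CC(=O)O)cc1OC | starting material
16 | 2-(2,4,5-trimethoxyphenyl)acetic trifluoroacetic anhydride | COc1cc(OC)c(CC(=O)OC(=O)C(F)(F)F)cc1OC | intermediate (not isolated)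
17 | 1-[4,6-dimethoxy-5-(3-methylbut-2-en-1-yl)-2,3-di(propan-2-yloxy)phenyl]-2-(2,4,5-trimethoxyphenyl)ethan-1-one | COc1cc(OC)c(CC(=O)c2c(OC)c(CC=C(C)C)c(OC)c(OC(C)C)c2OC(C)C)cc1OC | intermediate
18 | 1-[2-hydroxy-4,6-dimethoxy-5-(3-methylbut-2-en-1-yl)-3-(propan-2-yloxy)phenyl]-2-(2,4,5-trimethoxyphenyl)ethan-1-one | COc1cc(OC)c(CC(=O)c2c(OC)c(CC=C(C)C)c(OC)c(OC(C)C)c2O)cc1OC | intermediate
19 | 3-(dimethylamino)-1-[2-hydroxy-4,6-dimethoxy-5-(3-methylbut-2-en-1-yl)-3-(propan-2-yloxy)phenyl]-2-(2,4,5-trimethoxyphenyl)prop-2-en-1-one (alkene geometry not fixed) | CN(C)C=C(C(=O)c1c(OC)c(CC=C(C)C)c(OC)c(OC(C)C)c1O)c1cc(OC)c(OC)cc1OC | intermediate (not isolated)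
20 | 5,7-dimethoxy-6-(3-methylbut-2-en-1-yl)-8-(propan-2-yloxy)-3-(2,4,5-trimethoxyphenyl)-4H-chromen-4-one | COc1cc(OC)c(-c2coc3c(OC(C)C)c(OC)c(CC=C(C)C)c(OC)c3c2=O)cc1OC | intermediate
21 | 5,8-dihydroxy-7-methoxy-6-(3-methylbut-2-en-1-yl)-3-(2,4,5-trimethoxyphenyl)-4H-chromen-4-one | COc1cc(OC)c(-c2coc3c(O)c(OC)c(CC=C(C)C)c(O)c3c2=O)cc1OC | target

## Step count and least certain steps

Total: 10 steps. Longest linear sequence: 9 steps (1 through steps 1, 2, 3, 5, 6, 7, 8, 9 and 10); step 4 is a one-step branch.

**Step 5 (key step).** The most likely failure is loss of vinylketene 9 to dimerisation or oligomerisation before the alkyne captures it. An alkoxy-substituted ketene is a weaker electrophile than the alkyl- and aryl-substituted ketenes usually used, and a methyl ynol ether is only a moderate nucleophile. A second loss would be capture of 13 by 9 as an aryl ester, which the carbonate treatment should undo. The fallback changes the alkyne class and the way the O7 methyl group arrives. It sets out from 6 and 4.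
- Bromide 6 is coupled with HC≡CMgBr (CuCl cat., THF) to give 5-methylhex-4-en-1-yne F1.
- F1 is deprotonated with nBuLi and oxidised with LiOOtBu to lithium 5-methylhex-4-en-1-yn-1-olate F2, which is silylated in the same flask with iPr3SiOTf to triisopropyl[(5-methylhex-4-en-1-yn-1-yl)oxy]silane F3.
- Heating 4 with this more nucleophilic and thermally robust siloxyalkyne should give 2-(3-methylbut-2-en-1-yl)-4,5-di(propan-2-yloxy)-3-[(triisopropylsilyl)oxy]phenol F4.
- CsF and MeI in DMF desilylate F4 to 2-(3-methylbut-2-en-1-yl)-4,5-di(propan-2-yloxy)benzene-1,3-diol F5 and methylate both hydroxyls, so the sequence rejoins the route at 14.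

**Step 3.** The most likely failures are hydrogen delivery to the alkoxy-bearing terminus of the allylic radical, which would give the 3,4-dialkoxy isomer, and sigmatropic O-to-S transposition of 3 before reduction. Both termini of the radical are alpha to the carbonyl, so only spin distribution and hindrance separate them. The fallback replaces the radical chain by a two-electron reductive cleavage, in which the metal enolate should be protonated at the carbon that bore the leaving group. It sets out from 2: acetylation (Ac2O, pyridine, DMAP) gives (±)-4-oxo-2,3-di(propan-2-yloxy)cyclobut-2-en-1-yl acetate F6, and SmI2 (2.2 equiv) in THF–MeOH at −78 °C should give 4.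

**Step 7.** The most likely failure is attack of the trifluoroacetic acid released, or of the mixed anhydride itself, on the trisubstituted prenyl alkene (addition or alkene acylation) in competition with the hindered ring position. The fallback replaces electrophilic substitution by metalation and cross-coupling, with no acid present. It sets out from 14.
- 14 is lithiated at C4a, between the two ether oxygens, with nBuLi in THF at 0 °C to [4,6-dimethoxy-5-(3-methylbut-2-en-1-yl)-2,3-di(propan-2-yloxy)phenyl]lithium F7.
- F7 is transmetallated with ZnCl2 to the arylzinc chloride F8.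
- F8 is coupled under Pd(PPh3)4 catalysis with 2-(2,4,5-trimethoxyphenyl)acetyl chloride F9, made from 15 with oxalyl chloride, to give 17.

**Step 10.** The most likely failure is hydrochlorination of the prenyl alkene, or its cyclisation onto the newly freed 5-hydroxyl to a chroman, during reaction or quench, because here a strong Lewis acid and HCl meet a free hydroxyl ortho to the prenyl group. Over-cleavage at O7 next to the O8 borate is a lesser risk. The fallback moves the O8 unmasking to a stage where both oxygens flanking the prenyl group are still methylated, and uses a magnesium halide for O5. It sets out from 17.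
- Excess BCl3 (3 equiv, −78 → −20 °C) removes both isopropyl groups and gives 1-[2,3-dihydroxy-4,6-dimethoxy-5-(3-methylbut-2-en-1-yl)phenyl]-2-(2,4,5-trimethoxyphenyl)ethan-1-one F10.
- Me2NCH(OMe)2 in THF at 60 °C gives the enaminone F11, which closes to 8-hydroxy-5,7-dimethoxy-6-(3-methylbut-2-en-1-yl)-3-(2,4,5-trimethoxyphenyl)-4H-chromen-4-one F12.
- MgI2·OEt2 in THF–toluene at 60 °C removes only the carbonyl-chelated O5 methyl group and gives 21.

## Further compounds

F1 | step 5 | 5-methylhex-4-en-1-yne | C#CCC=C(C)C
F2 | step 5 | lithium 5-methylhex-4-en-1-yn-1-olate | [Li+].[O-]C#CCC=C(C)C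
F3 | step 5 | triisopropyl[(5-methylhex-4-en-1-yn-1-yl)oxy]silane | CC(C)=CCC#CO[Si](C(C)C)(C(C)C)C(C)C
F4 | step 5 | 2-(3-methylbut-2-en-1-yl)-4,5-di(propan-2-yloxy)-3-[(triisopropylsilyl)oxy]phenol | CC(C)Oc1cc(O)c(CC=C(C)C)c(O[Si](C(C)C)(C(C)C)C(C)C)c1OC(C)C
F5 | step 5 | 2-(3-methylbut-2-en-1-yl)-4,5-di(propan-2-yloxy)benzene-1,3-diol | CC(C)Oc1cc(O)c(CC=C(C)C)c(O)c1OC(C)C
F6 | step 3 | (±)-4-oxo-2,3-di(propan-2-yloxy)cyclobut-2-en-1-yl acetate | CC(=O)OC1C(=O)C(OC(C)C)=C1OC(C)C
F7 | step 7 | [4,6-dimethoxy-5-(3-methylbut-2-en-1-yl)-2,3-di(propan-2-yloxy)phenyl]lithium | [Li]c1c(OC)c(CC=C(C)C)c(OC)c(OC(C)C)c1OC(C)C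
F8 | step 7 | chloro[4,6-dimethoxy-5-(3-methylbut-2-en-1-yl)-2,3-di(propan-2-yloxy)phenyl]zinc | Cl[Zn]c1c(OC)c(CC=C(C)C)c(OC)c(OC(C)C)c1OC(C)C
F9 | step 7 | 2-(2,4,5-trimethoxyphenyl)acetyl chloride | COc1cc(OC)c(CC(=O)Cl)cc1OC
F10 | step 10 | 1-[2,3-dihydroxy-4,6-dimethoxy-5-(3-methylbut-2-en-1-yl)phenyl]-2-(2,4,5-trimethoxyphenyl)ethan-1-one | COc1cc(OC)c(CC(=O)c2c(OC)c(CC=C(C)C)c(OC)c(O)c2O)cc1OC
F11 | step 10 | 3-(dimethylamino)-1-[2,3-dihydroxy-4,6-dimethoxy-5-(3-methylbut-2-en-1-yl)phenyl]-2-(2,4,5-trimethoxyphenyl)prop-2-en-1-one (alkene geometry not fixed) | CN(C)C=C(C(=O)c1c(OC)c(CC=C(C)C)c(OC)c(O)c1O)c1cc(OC)c(OC)cc1OC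
F12 | step 10 | 8-hydroxy-5,7-dimethoxy-6-(3-methylbut-2-en-1-yl)-3-(2,4,5-trimethoxyphenyl)-4H-chromen-4-one | COc1cc(OC)c(-c2coc3c(O)c(OC)c(CC=C(C)C)c(OC)c3c2=O)cc1OC
A1 | alternative 1 | 4-methoxy-2-[2-oxo-2-(2,4,5-trimethoxyphenyl)ethoxy]-3,6-di(propan-2-yloxy)benzaldehyde | COc1cc(OC)c(C(=O)COc2c(OC(C)C)c(OC)cc(OC(C)C)c2C=O)cc1OC
A2 | alternative 1 | racemic 3-hydroxy-7-methoxy-5,8-di(propan-2-yloxy)-3-(2,4,5-trimethoxyphenyl)chroman-4-one | COc1cc(OC)c(C2(O)COc3c(OC(C)C)c(OC)cc(OC(C)C)c3C2=O)cc1OC
A3 | alternative 2 | racemic 4-hydroxy-3-methoxy-2-(3-methylbut-2-en-1-yl)-4-(1,4,8-trioxaspiro[4.5]dec-6-en-7-yl)cyclobut-2-en-1-one | O=C1C(CC=C(C)C)=C(OC)C1(O)C1=CC2(CCO1)OCCO2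
A4 | alternative 2 | 7-methoxy-6-(3-methylbut-2-en-1-yl)chroman-4-one-5,8-diol ethylene ketal | Oc1c(CC=C(C)C)c(OC)c(O)c2OCCC3(OCCO3)c12
A5 | alternative 3 | (Z)-3-[3-methoxy-2,5-di(propan-2-yloxy)phenoxy]-2-(2,4,5-trimethoxyphenyl)prop-2-enoic acid | OC(=O)/C(c1cc(OC)c(OC)cc1OC)=C\Oc1cc(OC(C)C)cc(OC)c1OC(C)C
A6 | alternative 3 | 7-methoxy-5,8-di(propan-2-yloxy)-3-(2,4,5-trimethoxyphenyl)-4H-chromen-4-one | COc1cc(OC)c(-c2coc3c(OC(C)C)c(OC)cc(OC(C)C)c3c2=O)cc1OC
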